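The readings were generated by integration with constants of no real substance.

The ochre flask came to me followed as far as 30.0 min, together with the warmer amber run, and I had to say where it stops and what could move it.

the same everywhere: starting material 0.050 M; free enzyme 25 µM
- ochre: solid second substrate 0.20 M; temperature 5 °C; the very flask that is asked about, followed so far
- amber: solid second substrate 0.20 M; temperature 11 °C; run made earlier
- flask: solid second substrate 0.200 M; temperature 5 °C; time 40 min

| run | time / min | product / % | starting material / % |
|---|---|---|---|
| ochre | 1.50 | 12.0 | 89.8 |
| ochre | 5.00 | 40.1 | 59.2 |
| ochre | 10.0 | 63.0 | 38.4 |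
| ochre | 15.0 | 73.6 | 27.4 |
| ochre | 20.0 | 78.0 | 22.4 |
| ochre | 25.0 | 79.2 | 19.7 |
| ochre | 30.0 | 81.2 | 19.2 |
| amber | 1.50 | 4.4 | 92.5 |
| amber | 5.00 | 13.1 | 86.2 |
| amber | 10.0 | 12.9 | 85.2 |
| amber | 15.0 | 12.2 | 85.0 |
| amber | 20.0 | 12.2 | 85.7 |
| amber | 25.0 | 13.7 | 86.2 |
| amber | 30.0 | 14.3 | 87.7 |

(each reading ± 1 percentage point)

- east: change nothing and wait 80 min more
- north-west: at 40 min add free enzyme, 50.0% of the amount charged, then wait 80 min
- north-east: at 40 min raise the temperature by 10 K, then wait 80 min
- south-east: at 40 min take out 90% of the product then present, then wait 80 min

- as a solid, counted per litre of solution: solid second substrate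
- product taken out counts as made
- the analysis behind the earlier runs scatters by 1 percentage point, standard deviation
- what may be going on: free enzyme -> unfolded enzyme; starting material + free enzyme <-> starting complex; second substrate + starting complex <-> ternary complex; ternary complex -> free enzyme + product; solid second substrate <-> second substrate
- at the start none of the solid second substrate is in solution
- additions bring no volume worth counting

- product, in percent of the starting material first charged, at 40 min
- which option adds most product ("none" when 2 percentage points or less is all one gets) (east / north-west / north-east / south-east / none)
- product present, with what was taken out counted in, in percent of the starting material first charged, after north-west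
- product present, with what was taken out counted in, in percent of the starting material first charged, after south-east

I turned the question round: for north-west to fail, the ochre stop would need a cause that fresh free enzyme could not touch. Running out of solid second substrate was not that cause, because the ochre run had made 0.0406 M of product against a charge of 0.20 M, less than the solid charged. Equilibrium looked no better: product over starting material at the last reading was 4.23 in the ochre run at 5 °C and 0.163 in the amber run at 11 °C, a factor of 25.9 that I could not accept as a shifted equilibrium. So I took the enzyme to be dying.

I treated the rate as pseudo-first-order in starting material, with rate constant κ[free enzyme], κ being a constant and a the fraction of starting material left: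

−d(ln a)/dt = κ[free enzyme]

L = −ln(a at the stop) = κ∫[free enzyme]dt

The last ochre reading, taken as the stop, gave L = 1.65, the enzyme budget: the logarithmic conversion a charge of free enzyme buys before it dies, which I took as proportional to that charge at fixed temperature and fixed second substrate. My own reckoning for north-west, with 50.0% added, was:

left = 19.2% × exp(−50.0% × L) = 8.41%

That meant product 91.6%, a gain of 11 percentage points, above the margin. The last two starting-material readings differed by 0.5 points, less than the scatter, so I expected little from waiting.

The forecast gave 81.5% now, north-west as best, 92% after north-west and 82% after south-east, on the ground that “The enzyme is dying, and faster when warmer.” Its north-west figure stood slightly above mine.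

The flask gave 82.4%, with north-west best at 11 points added, 93.9% after it and 82.9% after south-east.

    free enzyme → unfolded enzyme (k = 0.00221 /s, Ea = 231 kJ/mol)
    starting material + free enzyme ⇌ starting complex (K = 7.80 /M, k = 3460 /M/s, Ea = 13.0 kJ/mol, ΔH = 0 kJ/mol)
    second substrate + starting complex ⇌ ternary complex (K = 45.0 /M, k = 28000 /M/s, Ea = 23.0 kJ/mol, ΔH = −53.0 kJ/mol)
    ternary complex → free enzyme + product (k = 32.6 /s, Ea = 51.0 kJ/mol)
    solid second substrate ⇌ second substrate, rate k5*(cs5 - [second substrate]) while solid is left; crystals form when [second substrate] > cs5 (solubility = 18.0 mM, k = 0.0208 /s)
    (constants at 5 °C)

The flask held 18% of its starting material at 40.0 min, a budget of 1.74 against my 1.65 from the reading at 30.0 min. A neighbour charged with 6.2 × 10⁻⁶ M of free enzyme should have a budget of 0.409, which leaves 66.4%. That neighbour held 63.4% of its starting material at 40.0 min, with product at 36.6%.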